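**Strategy.** Dibenzofuran numbering is used (ring C: C1–C4, C4a, C9b). In ring C the hydroxyl sits at C3, β to the ether carbon C4a, which is flanked by the quaternary C9b. Read as a latent ketone, C4a turns C3–C4 into an aldol bond and C9b–C1 into a Michael bond, so C1–C3 is acrolein. One cinchona-catalysed Michael/aldol domino of an α-aryl-α-cyano methyl ketone with acrolein forges both bonds, sets C9b by catalysis and relays it to C3; reductive etherification then closes the furan ring. The nitrile becomes the Z-acrylate, the aryl iodide the Z-cinnamamide, and lactamisation onto spermidine closes the macrocycle.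

Key step: step 4

Remark: the sense of induction of 6'-hydroxy cinchona bases with this acyclic α-aryl-α-cyano ketone is assumed to follow the cupreidine series; should the (S)-adduct form, the cupreine-derived pseudoenantiomer would be used in the same way.

Step 1
Reactants: 1 2-(2-hydroxyphenyl)acetonitrile
Product: 2 2-(2-hydroxy-5-iodophenyl)acetonitrile
Conditions: NIS (1.05 equiv), TsOH·H2O (10 mol %), MeCN, 0 °C to rt
Reagents that add atoms: N-iodosuccinimide O=C1CCC(=O)N1I
Why: Electrophilic aromatic iodination: the free hydroxyl directs the acid-activated iodine donor to the para position (C5), the ortho site being slower, and no stereocentre is formed.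

Step 2
Reactants: 2 2-(2-hydroxy-5-iodophenyl)acetonitrile
Product: 3 2-[5-iodo-2-(methoxymethoxy)phenyl]acetonitrile
Conditions: MOMCl (1.3 equiv), i-Pr2NEt (2 equiv), CH2Cl2, 0 °C to rt
Reagents that add atoms: chloromethyl methyl ether COCCl
Why: Williamson-type O-alkylation (MOM ether formation) masks the phenol, which would otherwise close on the ketone of 4 and aromatise to a 2-methylbenzofuran.

Step 3
Reactants: 3 2-[5-iodo-2-(methoxymethoxy)phenyl]acetonitrile
Product: 4 2-[5-iodo-2-(methoxymethoxy)phenyl]-3-oxobutanenitrile (racemic)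
Conditions: t-BuOK (2.2 equiv), EtOAc (3 equiv), THF, 0 °C to rt; then 1 M HCl
Reagents that add atoms: ethyl acetate CCOC(C)=O
Why: Claisen-type C-acylation of the benzylic nitrile anion by ethyl acetate, driven by deprotonation of the product to its stabilised enolate; the new centre is configurationally labile and is fixed only in step 4.

Step 4
Reactants: 4 2-[5-iodo-2-(methoxymethoxy)phenyl]-3-oxobutanenitrile, 5 acrolein (1.2 equiv)
Product: 7 (1R,4R)-4-hydroxy-1-[5-iodo-2-(methoxymethoxy)phenyl]-2-oxocyclohexane-1-carbonitrile, via Michael adduct 6 (not isolated)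
Conditions: 9-O-(9-phenanthryl)cupreidine (10 mol %), CH2Cl2, −25 °C; then DBU (20 mol %), −25 to 0 °C, same flask; AcOH quench
Reagents that add atoms: none
Why: The quinuclidine nitrogen of the bifunctional cinchona base deprotonates the acidic α-aryl-α-cyano ketone 4 while the 6'-hydroxyl binds acrolein, so conjugate addition inside the chiral ion pair forms C9b–C1 and sets the quaternary centre of 6 by catalyst control (asymmetric Michael addition of a trisubstituted carbon acid to an enal). DBU then enolises the only enolisable position of the ketone, the methyl group, and the enolate adds to the tethered aldehyde to form C3–C4 (intramolecular aldol; together a Michael/aldol domino, i.e. a Robinson-type annulation stopped at the ketol). The one ring that closes, the cyclohexanone, does so by a 6-(enolendo)-exo-trig closure. The carbinol centre is set by substrate control: in the chair-like transition state the large aryl group on the quaternary carbon should sit pseudo-axial to avoid A(1,2) strain with the enolate oxygen and the aldehyde oxygen pseudo-equatorial, which places the hydroxyl cis to the aryl group, i.e. (1R,4R). The step needs enantioface selectivity at the prochiral carbanion (secured by the catalyst), 1,4- over 1,2-addition (secured by the soft, stabilised carbanion) and a kinetic quench at low temperature so that neither retro-Michael or retro-aldol exchange nor dehydration to the enone erodes the two centres.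

Step 5
Reactants: 7 (1R,4R)-4-hydroxy-1-[5-iodo-2-(methoxymethoxy)phenyl]-2-oxocyclohexane-1-carbonitrile
Product: 9 (3R,4aR,9bR)-3-hydroxy-8-iodo-1,2,3,4,4a,9b-hexahydrodibenzo[b,d]furan-9b-carbonitrile, via hemiketal 8 (not isolated)
Conditions: Et3SiH (5 equiv), TFA/CH2Cl2 (1:1), 0 °C to rt; then K2CO3, MeOH, rt (cleaves any trifluoroacetate ester)
Reagents that add atoms: none
Why: Acid removes the MOM acetal, the freed phenol closes on the ketone to the five-membered hemiketal 8, and ionic hydrogenation (reductive etherification: oxocarbenium ion trapped by Et3SiH) delivers hydride to C4a on the face opposite C1, the only trajectory that leads to the cis-fused furan, so C4a is set as R by the quaternary C9b.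

Step 6
Reactants: 9 (3R,4aR,9bR)-3-hydroxy-8-iodo-1,2,3,4,4a,9b-hexahydrodibenzo[b,d]furan-9b-carbonitrile
Product: 11 (3R,4aR,9bS)-3-hydroxy-8-iodo-1,2,3,4,4a,9b-hexahydrodibenzo[b,d]furan-9b-carbaldehyde, via aldimine 10 (not isolated)
Conditions: i-Bu2AlH (2.5 equiv), CH2Cl2, −78 to −40 °C; then aq. potassium sodium tartrate, rt
Reagents that add atoms: water O
Why: Partial nitrile reduction: i-Bu2AlH adds once to give the N-aluminated aldimine, hydrolysed on work-up to the aldehyde (the first equivalent is consumed by the hydroxyl), and the fully substituted C9b can neither epimerise nor undergo β-elimination.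

Step 7
Reactants: 11 (3R,4aR,9bS)-3-hydroxy-8-iodo-1,2,3,4,4a,9b-hexahydrodibenzo[b,d]furan-9b-carbaldehyde, 12 methyl 2-[bis(2,2,2-trifluoroethoxy)phosphoryl]acetate (1.3 equiv)
Product: 13 methyl (2Z)-3-[(3R,4aR,9bS)-3-hydroxy-8-iodo-1,2,3,4,4a,9b-hexahydrodibenzo[b,d]furan-9b-yl]prop-2-enoate
Conditions: KN(SiMe3)2 (1.25 equiv), 18-crown-6 (4 equiv), THF, −78 °C; anion preformed, then 11
Reagents that add atoms: none
Why: Still–Gennari olefination: the electron-poor bis(trifluoroethyl) phosphonate anion adds under dissociating conditions and the kinetic adduct collapses faster than it equilibrates, which should give the (Z)-enoate from the non-enolisable α-quaternary aldehyde.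

Step 8
Reactants: 14 tert-butyl N-(3-aminopropyl)-N-{4-[(tert-butoxycarbonyl)amino]butyl}carbamate (N1,N5-bis-Boc-spermidine), 15 propiolic acid
Product: 16 tert-butyl N-{4-[(tert-butoxycarbonyl)amino]butyl}-N-[3-(prop-2-ynoylamino)propyl]carbamate
Conditions: DCC (1.1 equiv), CH2Cl2, 0 °C
Reagents that add atoms: none
Why: Carbodiimide-mediated amide coupling: at 0 °C and without a nucleophilic catalyst, N-acylation of the only free (primary) amine should outrun conjugate addition to the alkynoate.

Step 9
Reactants: 13 methyl (2Z)-3-[(3R,4aR,9bS)-3-hydroxy-8-iodo-1,2,3,4,4a,9b-hexahydrodibenzo[b,d]furan-9b-yl]prop-2-enoate, 16 tert-butyl N-{4-[(tert-butoxycarbonyl)amino]butyl}-N-[3-(prop-2-ynoylamino)propyl]carbamate (1.3 equiv)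
Product: 17 aryl ynamide: 13 with iodine replaced by the C≡C–C(O)NH(CH2)3N(Boc)(CH2)4NHBoc chain of 16, (3R,4aR,9bS), enoate Z
Conditions: Pd(PPh3)2Cl2 (5 mol %), CuI (10 mol %), Et3N (3 equiv), THF, rt
Reagents that add atoms: none
Why: Sonogashira coupling: the catalyst inserts only into the aryl C–I bond and the copper acetylide of the ynamide transmetallates at room temperature, conditions under which the (Z)-enoate, the free alcohol and both carbamates are inert.

Step 10
Reactants: 17 aryl ynamide
Product: 18 (Z,Z)-ester: 17 with the alkyne reduced to the (Z)-cinnamamide, (3R,4aR,9bS)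
Conditions: H2 (1 atm), Pd/CaCO3 poisoned with Pb(OAc)2 (Lindlar catalyst), quinoline, EtOAc/MeOH, rt, dark
Reagents that add atoms: none
Why: Lindlar semi-hydrogenation: syn delivery of one equivalent of hydrogen on the poisoned surface should give the (Z)-cinnamamide, while the existing enoate and the product alkene are not reduced.

Step 11
Reactants: 18 (Z,Z)-ester
Product: 19 (Z,Z)-acid: (2Z)-3-[(3R,4aR,9bS)-8-{(1Z)-3-[(3-{(tert-butoxycarbonyl)[4-(tert-butoxycarbonylamino)butyl]amino}propyl)amino]-3-oxoprop-1-en-1-yl}-3-hydroxy-1,2,3,4,4a,9b-hexahydrodibenzo[b,d]furan-9b-yl]prop-2-enoic acid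
Conditions: LiOH·H2O (3 equiv), THF/MeOH/H2O, 0 °C to rt; then 1 M HCl to pH 4
Reagents that add atoms: lithium hydroxide [Li+].[OH-]
Why: Saponification of the methyl ester; the carbamates and the secondary amide are stable to LiOH at room temperature, and acidification only to pH 4 keeps both Boc groups.

Step 12
Reactants: 19 (Z,Z)-acid
Product: 22 CNP0243477.1 (20-membered (Z,Z)-bis-enamide lactam; 3R,4aR,9bS), via seco amino acid 20 (not isolated), via pentafluorophenyl ester 21 (not isolated)
Conditions: TFA/CH2Cl2 (1:4), 0 °C, then evaporation; then pentafluorophenyl diphenylphosphinate (1.5 equiv), i-Pr2NEt (6 equiv), DMF, 0.001 M, slow addition, rt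
Reagents that add atoms: none
Why: Acidolysis of both Boc groups followed by macrolactamisation through the pentafluorophenyl active ester under high dilution: the unhindered primary amine of the butyl arm should acylate faster than the internal dialkylamine and the two (Z)-alkenes fold the chain towards the 20-membered lactam; no stereocentre is touched.

**Compound list**

1 | 2-(2-hydroxyphenyl)acetonitrile | N#CCc1ccccc1O | starting material
2 | 2-(2-hydroxy-5-iodophenyl)acetonitrile | N#CCc1cc(I)ccc1O | intermediate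
3 | 2-[5-iodo-2-(methoxymethoxy)phenyl]acetonitrile | N#CCc1cc(I)ccc1OCOC | intermediate
4 | 2-[5-iodo-2-(methoxymethoxy)phenyl]-3-oxobutanenitrile (racemic, enolisable) | CC(=O)C(C#N)c1cc(I)ccc1OCOC | intermediate
5 | acrolein (prop-2-enal) | C=CC=O | starting material
6 | (2R)-2-acetyl-2-[5-iodo-2-(methoxymethoxy)phenyl]-5-oxopentanenitrile (not isolated) | N#C[C@](C(C)=O)(c1cc(I)ccc1OCOC)CCC=O | intermediate
7 | (1R,4R)-4-hydroxy-1-[5-iodo-2-(methoxymethoxy)phenyl]-2-oxocyclohexane-1-carbonitrile (hydroxyl cis to aryl) | N#C[C@]1(c2cc(I)ccc2OCOC)CC[C@@H](O)CC1=O | intermediate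
8 | (3R,4aR,9bR)-3,4a-dihydroxy-8-iodo-1,2,3,4,4a,9b-hexahydrodibenzo[b,d]furan-9b-carbonitrile (cis-fused hemiketal, not isolated) | N#C[C@]12CC[C@@H](O)C[C@@]1(O)Oc1ccc(I)cc12 | intermediate
9 | (3R,4aR,9bR)-3-hydroxy-8-iodo-1,2,3,4,4a,9b-hexahydrodibenzo[b,d]furan-9b-carbonitrile (cis-fused; hydroxyl cis to ring oxygen) | N#C[C@]12CC[C@@H](O)C[C@H]1Oc1ccc(I)cc12 | intermediate
10 | (3R,4aR,9bR)-9b-(iminomethyl)-8-iodo-1,2,3,4,4a,9b-hexahydrodibenzo[b,d]furan-3-ol (not isolated) | N=C[C@]12CC[C@@H](O)C[C@H]1Oc1ccc(I)cc12 | intermediate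
11 | (3R,4aR,9bS)-3-hydroxy-8-iodo-1,2,3,4,4a,9b-hexahydrodibenzo[b,d]furan-9b-carbaldehyde | O=C[C@]12CC[C@@H](O)C[C@H]1Oc1ccc(I)cc12 | intermediate
12 | methyl 2-[bis(2,2,2-trifluoroethoxy)phosphoryl]acetate | COC(=O)CP(=O)(OCC(F)(F)F)OCC(F)(F)F | starting material
13 | methyl (2Z)-3-[(3R,4aR,9bS)-3-hydroxy-8-iodo-1,2,3,4,4a,9b-hexahydrodibenzo[b,d]furan-9b-yl]prop-2-enoate | COC(=O)/C=C\[C@]12CC[C@@H](O)C[C@H]1Oc1ccc(I)cc12 | intermediate
14 | tert-butyl N-(3-aminopropyl)-N-{4-[(tert-butoxycarbonyl)amino]butyl}carbamate (N1,N5-bis-Boc-spermidine) | NCCCN(CCCCNC(=O)OC(C)(C)C)C(=O)OC(C)(C)C | starting material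
15 | propiolic acid (prop-2-ynoic acid) | C#CC(=O)O | starting material
16 | tert-butyl N-{4-[(tert-butoxycarbonyl)amino]butyl}-N-[3-(prop-2-ynoylamino)propyl]carbamate | C#CC(=O)NCCCN(CCCCNC(=O)OC(C)(C)C)C(=O)OC(C)(C)C | intermediate
17 | methyl (2Z)-3-[(3R,4aR,9bS)-8-{3-[(3-{(tert-butoxycarbonyl)[4-(tert-butoxycarbonylamino)butyl]amino}propyl)amino]-3-oxoprop-1-yn-1-yl}-3-hydroxy-1,2,3,4,4a,9b-hexahydrodibenzo[b,d]furan-9b-yl]prop-2-enoate | COC(=O)/C=C\[C@]12CC[C@@H](O)C[C@H]1Oc1ccc(C#CC(=O)NCCCN(CCCCNC(=O)OC(C)(C)C)C(=O)OC(C)(C)C)cc12 | intermediate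
18 | methyl (2Z)-3-[(3R,4aR,9bS)-8-{(1Z)-3-[(3-{(tert-butoxycarbonyl)[4-(tert-butoxycarbonylamino)butyl]amino}propyl)amino]-3-oxoprop-1-en-1-yl}-3-hydroxy-1,2,3,4,4a,9b-hexahydrodibenzo[b,d]furan-9b-yl]prop-2-enoate | COC(=O)/C=C\[C@]12CC[C@@H](O)C[C@H]1Oc1ccc(/C=C\C(=O)NCCCN(CCCCNC(=O)OC(C)(C)C)C(=O)OC(C)(C)C)cc12 | intermediate
19 | the carboxylic acid of 18 (both alkenes Z; 3R,4aR,9bS) | OC(=O)/C=C\[C@]12CC[C@@H](O)C[C@H]1Oc1ccc(/C=C\C(=O)NCCCN(CCCCNC(=O)OC(C)(C)C)C(=O)OC(C)(C)C)cc12 | intermediate
20 | (2Z)-3-[(3R,4aR,9bS)-8-{(1Z)-3-[(3-{[4-aminobutyl]amino}propyl)amino]-3-oxoprop-1-en-1-yl}-3-hydroxy-1,2,3,4,4a,9b-hexahydrodibenzo[b,d]furan-9b-yl]prop-2-enoic acid (formed as bis-trifluoroacetate salt, not isolated) | OC(=O)/C=C\[C@]12CC[C@@H](O)C[C@H]1Oc1ccc(/C=C\C(=O)NCCCNCCCCN)cc12 | intermediate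
21 | pentafluorophenyl ester of 20 (not isolated) | O=C(Oc1c(F)c(F)c(F)c(F)c1F)/C=C\[C@]12CC[C@@H](O)C[C@H]1Oc1ccc(/C=C\C(=O)NCCCNCCCCN)cc12 | intermediate
22 | CNP0243477.1: macrolactam of 20 between the terminal butyl-arm amine and the C9b (Z)-acrylic acid; (3R,4aR,9bS), hydroxyl cis to the ring oxygen, both enamides Z | O=C1/C=C\[C@]23CC[C@@H](O)C[C@H]2Oc2ccc(cc23)/C=C\C(=O)NCCCNCCCCN1 | target

**Totals.** Total step count: 12. Longest linear sequence: 11 steps (steps 1–7 and 9–12); step 8 is a one-step side branch.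

**Steps most likely to fail**

1. Step 4. The relay from C9b to the carbinol carbon may be lost: closure through the competing chair (aryl pseudo-equatorial) or retro-aldol equilibration under the amidine would give the C3 epimer. The fallback sets C3 by reagent control on the rigid tricycle instead of by the aldol. It sets out from 9 as it would then emerge from step 5, mixed with its C3 epimer (3S,4aR,9bR)-3-hydroxy-8-iodo-1,2,3,4,4a,9b-hexahydrodibenzo[b,d]furan-9b-carbonitrile F1. Both are oxidised (Dess–Martin periodinane, NaHCO3, CH2Cl2) to the single ketone (4aR,9bR)-8-iodo-3-oxo-1,2,3,4,4a,9b-hexahydrodibenzo[b,d]furan-9b-carbonitrile F2. With the small nitrile axial and the ring oxygen axial in the preferred chair, LiBH(s-Bu)3 (THF, −78 °C) should attack equatorially, away from the syn-axial oxygen, and give the axial alcohol cis to the ring oxygen. The sequence comes back to the route at 9.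

2. Step 5. Ionisation of the hemiketal next to the nitrile-bearing quaternary carbon may be slow, so that acid-promoted dehydration of the β-hydroxy ketone or closure of the phenol on the nitrile overtakes hydride transfer. The fallback forms the C4a–O bond by SN2 displacement instead of oxocarbenium reduction and sets out from 7. Hydroxyl-directed Evans–Saksena reduction (Me4NBH(OAc)3, MeCN/AcOH, −20 °C) should give the anti-1,3-diol (1R,2S,4R)-2,4-dihydroxy-1-[5-iodo-2-(methoxymethoxy)phenyl]cyclohexane-1-carbonitrile F3, whose new hydroxyl is trans to the aryl group. MOM cleavage (2 M aq. HCl, THF, 40 °C) gives (1R,2S,4R)-2,4-dihydroxy-1-(2-hydroxy-5-iodophenyl)cyclohexane-1-carbonitrile F4. Mitsunobu etherification (PPh3, diisopropyl azodicarboxylate, THF, 0 °C to rt) closes the furan with inversion at C4a; the phenol can reach only this carbinol from the rear. The sequence comes back at 9.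

3. Step 12. Acylation of the internal secondary amine (a 15-membered tertiary lactam) and intermolecular oligomerisation may compete with closure onto the primary amine. The fallback replaces intrinsic chemoselectivity by protecting-group control and sets out from 20, isolated as its salt. Benzaldehyde (1 equiv, Et3N, MeOH) condenses only with the primary amine to give the terminal N-benzylidene imine of 20 F5. Boc2O then caps the internal amine to give the N-Boc imine F6, and aq. KHSO4 releases the internal-N-Boc amino acid F7. The same pentafluorophenyl diphenylphosphinate cyclisation gives the internal-N-Boc macrolactam F8, and TFA/CH2Cl2 removes the carbamate. The sequence comes back at 22.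

**Further compounds**

F1 | step 4 | (3S,4aR,9bR)-3-hydroxy-8-iodo-1,2,3,4,4a,9b-hexahydrodibenzo[b,d]furan-9b-carbonitrile | N#C[C@]12CC[C@H](O)C[C@H]1Oc1ccc(I)cc12
F2 | step 4 | (4aR,9bR)-8-iodo-3-oxo-1,2,3,4,4a,9b-hexahydrodibenzo[b,d]furan-9b-carbonitrile | N#C[C@]12CCC(=O)C[C@H]1Oc1ccc(I)cc12
F3 | step 5 | (1R,2S,4R)-2,4-dihydroxy-1-[5-iodo-2-(methoxymethoxy)phenyl]cyclohexane-1-carbonitrile | N#C[C@]1(c2cc(I)ccc2OCOC)CC[C@@H](O)C[C@@H]1O
F4 | step 5 | (1R,2S,4R)-2,4-dihydroxy-1-(2-hydroxy-5-iodophenyl)cyclohexane-1-carbonitrile | N#C[C@]1(c2cc(I)ccc2O)CC[C@@H](O)C[C@@H]1O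
F5 | step 12 | terminal N-benzylidene imine of 20 | OC(=O)/C=C\[C@]12CC[C@@H](O)C[C@H]1Oc1ccc(/C=C\C(=O)NCCCNCCCC/N=C/c3ccccc3)cc12
F6 | step 12 | internal-N-Boc derivative of F5 | OC(=O)/C=C\[C@]12CC[C@@H](O)C[C@H]1Oc1ccc(/C=C\C(=O)NCCCN(CCCC/N=C/c3ccccc3)C(=O)OC(C)(C)C)cc12
F7 | step 12 | internal-N-Boc amino acid | OC(=O)/C=C\[C@]12CC[C@@H](O)C[C@H]1Oc1ccc(/C=C\C(=O)NCCCN(CCCCN)C(=O)OC(C)(C)C)cc12
F8 | step 12 | internal-N-Boc macrolactam | O=C1/C=C\[C@]23CC[C@@H](O)C[C@H]2Oc2ccc(cc23)/C=C\C(=O)NCCCN(C(=O)OC(C)(C)C)CCCCN1
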